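The allowance a catalyst has for one turnover, held against the time a turnover takes: this flask rests on that comparison.

starting material 20 mM; reagent 50.0 mM; free catalyst 2.0 mM; time 5.0 min

    reagent + catalyst intermediate B ⇌ catalyst intermediate C (K1 = 7.2 L mol⁻¹, k1 = 321 L mol⁻¹ s⁻¹)
    catalyst intermediate D ⇌ by-product + catalyst intermediate E (K2 = 0.00720 M, k2 = 0.204 s⁻¹)
    reagent + by-product ⇌ idle adduct, settled at all times (K3 = 1510 L mol⁻¹)
    reagent + free catalyst + target → free catalyst + over-reaction product (k4 = 13.1 L² mol⁻² s⁻¹)
    catalyst intermediate E → free catalyst + target (k5 = 1.68 s⁻¹)
    catalyst intermediate C → catalyst intermediate D (k6 = 0.449 s⁻¹)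
    starting material + free catalyst → catalyst intermediate A (k7 = 8.37 L mol⁻¹ s⁻¹)
    catalyst intermediate A → catalyst intermediate B (k8 = 6.70 s⁻¹)

- part of the starting material that has reacted at 5.0 min
- share of the unused reagent that is free and not bound as idle adduct, at 5.0 min

- by-product is meant together with its idle adduct
- run time (flask): 5.0 min

I count turnovers. Full conversion asks 10.0 turnovers of each catalyst, so the allowance, the run time shared out over those turnovers, is 30.0 s.

The turnover time is the sum of the waits around the cycle. At the charge, free catalyst waits 5.97 s for starting material, and catalyst intermediate B waits 6.19 s for reagent, through its weak balance with catalyst intermediate C. The steps that need no partner add 7.87 s. That makes 20.0 s, shorter than the allowance.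

But the first two waits grow. Each turnover uses one reagent, and its by-product binds another, because the binding term is 76. Summing the waits over 9.00 turnovers, until the starting material equals the catalyst, gives 5.11 min. The mean is 34.1 s, longer than the allowance. Allowance over mean gives me 88.0 % reacted, with 43.7 % of the unused reagent free.

The forecast, lying a little above me on both, says 90 % and 47 %, with by-product that “ties up roughly one reagent each as idle adduct”.

The flask gives 90.1 % reacted and 47.5 % of the unused reagent free. Target and over-reaction product together make 8.66 finished turnovers per catalyst, so each took 34.6 s on average; the rest of the part reacted is still on the catalyst, of which 65.2 % stands free. Trimming the catalyst to 1.75 mM cuts the allowance to 26.2 s and moves the part reacted by 5 points. The neighbour flask with 50 mM of starting material has an allowance of 12.0 s, below the 16.4 s a turnover takes at its charge, and it ends with 48.7 % reacted.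

The rate constants stand for no real mixture; the rest is arithmetic.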